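**The question.** Target is what you want from this flask, and what matters is how it stands against side product, early and at the end.

| flask | substrate | reagent | free catalyst | impurity | remark | time |
|---|---|---|---|---|---|---|
| ochre | 1.2 M | 2.6 M | 12 mM | 2 mM | run made earlier |  |
| flask | 1.2 M | 1.32 M | 12 mM | 2.0 mM |  | 15 d |

- ochre (time / h: target / %, side product / %): 3.00: 1.0, 0.7; 5.00: 2.6, 1.0; 10.0: 6.5, 3.6; 20.0: 13.0, 7.4; 40.0: 19.9, 14.9

(each reading ± 0.5 percentage points)

1. ratio of target to side product at 5.0 h
2. ratio of target to side product at 15 d

**One route.** Picture the target route by itself: the ratio has no denominator, so the number begins with the second route.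

**Second route.** Add the side route and the ratio compares two rates. I take the ochre readings from 5.00 h to 20.0 h together, which gives a ratio of 1.84. Divided by the ochre reagent charge this is 0.708 M⁻¹: the split, target made per side product made for each molar of reagent, a selectivity factor at fixed charges of catalyst and impurity. One run cannot test my assumption that reagent enters the target route once and the side route not at all. This flask has the ochre charges of catalyst and impurity, so whatever impurity does is inside the split, and its early ratio is the split times 1.32 M, which is 0.935.

**Dying catalyst.** In the ochre run the gains from 20.0 h to 40.0 h stand at 0.920, half the earlier ratio, so the comparison drifts downward. Suppose free catalyst, lost first-order, feeds both routes and acts on the target route a second time. Then target's rate follows its square and side product's its first power, and the totals in this flask end at 0.467, half the early ratio.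

**The forecast.** The forecast gives 1.8 and 0.7, reasoning: “I assume both routes respond similarly”. My reckoning is lower on both counts.

**The result.** The flask gives 1.01 and 0.421, against my 0.935 and 0.467.

    substrate + free catalyst ⇌ free catalyst + intermediate (K = 0.780, k = 0.0338 M⁻¹ min⁻¹)
    intermediate → side product (k = 0.00130 min⁻¹)
    reagent + free catalyst + intermediate → free catalyst + target (k = 0.108 M⁻² min⁻¹)
    free catalyst → spent catalyst A (k = 4.09 × 10⁻⁴ min⁻¹)
    free catalyst + impurity → spent catalyst B (k = 5.04 M⁻¹ min⁻¹)

**What happened.** Impurity went early, at 0% by 1.50 d, taking 16.7% of the catalyst into spent catalyst B, while substrate passed through intermediate to target and side product. By 7.50 d free catalyst stood at 1.00% and spent catalyst A at 82.3%, and at 15.0 d this flask held target at 15.7% with 47% of the substrate and 86% of the reagent left.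

**Second flask.** For a neighbour flask with 2.2 M of reagent the split gives 1.56 early and 0.779 at the end; that flask computes to 1.68 and 0.700.

The earlier runs and the new flask are simulated on assumed constants; the scatter is artificial.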